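# Proposed total synthesis of CNP0288291.1 by late, biomimetic construction of the resorcylic acid ring

## Analysis of the target

The target is 2-[(8Z,10R)-10-acetoxypentadec-8-en-1-yl]-4,6-dihydroxybenzoic acid, a 6-alkyl-β-resorcylic acid. In its benzene ring (ring A), C1 carries the carboxyl group, C2 and C4 carry hydroxyl groups, C3 and C5 are CH, and C6 carries an unbranched C15 chain. The chain has seven methylene groups (C1'–C7'), a Z double bond C8'=C9', the only stereocentre C10' (R, O-acetylated, allylic) and an n-pentyl end (C11'–C15'). The stereocentre lies nine bonds from the ring, so nothing in the ring can control it; it has to be bought or set by a reagent.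

The sensitive groups are:
- the allylic acetate, which is cleaved by hydroxide or alkoxide and can be ionised by strong acid or by zerovalent palladium;
- the Z-alkene;
- the β-resorcylic acid, which decarboxylates on heating or in strong acid.

The difficulty is chemoselectivity, not complexity. The single acetyl group sits on the least acidic of four oxygen functions, so any plan that frees the phenols and the carboxyl group at the end by hydrolysis or ether cleavage loses the acetate, and a late acetylation would hit the phenols first.

The feature that invites the strategy is the substitution pattern of ring A: carboxyl at C1, oxygen at C2 and C4, hydrogen at C3 and C5, alkyl at C6. This is the folding pattern of a tetraketide. The carboxyl carbon and C1–C6 of ring A correspond to C1 and C2–C7 of a 3,5,7-trioxoalkanoate in which C2 and C7 are joined by an aldol condensation. Ring A can therefore be made last, from an open chain that already carries the finished side chain with its acetate, and with the ester chosen at the moment the ring forms.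

## Retrosynthetic reasoning

**23 to 22.** The free acid is released last from the 2-(trimethylsilyl)ethyl ester 22. This ester is cleaved at silicon and not at a carbonyl carbon, so the one deprotection of the route cannot compete with the acetate. No phenol protecting group is needed at any stage.

**22 to 18 (key disconnection).** Ring A is opened at the C1–C6 bond and the ester C–O bond is cut. This leads through aldol adduct 21 to the open triketo ester 20, through 20 to acylketene 19, and through 19 to diketo-dioxinone 18, in which the 1,3-dioxin-4-one ring masks the terminal β-keto ester. The cut is placed at C1–C6 because this is the bond between the only doubly activated methylene of 20 and a ketone six atoms away. What is gained is the whole aromatic ring with its four substituents and a freely chosen ester in one operation, from an acyclic precursor, under conditions (neutral heat, an amine) that the acetate tolerates. The forward reaction has to achieve cycloreversion, capture of the ketene by an alcohol, C-aldol closure and dehydration.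

**18 to 9 and 15.** The dioxo chain of 18 is cut between the acyl carbon of the fatty acid part and the central methylene. This gives acid chloride 9, which holds all stereochemical information, and keto ester dioxinone 15, a triketide building block. The allyl ester of 15 makes its C2 acidic enough for soft enolisation, which tolerates the acetate of 9. After C-acylation to 16 the ester is removed by palladium-catalysed deallylation and decarboxylation through acid 17.

**15 to 11 and 12; 11 to 10.** The bond between the ketone of 15 and the dioxinone methylene is cut. Forward, dienolate 14 of dioxinone 12 is acylated at its γ-carbon by acid chloride 13, made from half ester 11. Half ester 11 comes from 10 by ring opening.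

**9 to 8, 6 and 5.** These are functional group changes only: acid chloride from acid 8, acetate from alcohol 6, and the Z-alkene of 6 from the alkyne of 5 by syn semi-hydrogenation. The alkyne is the reason for the next cut.

**5 to 1 and 2.** The sp–sp3 bond C8–C9 of 5 is cut. Forward, the dianion 3 of the enantiopure propargylic alcohol 1 is alkylated by the lithium salt 4 of bromo acid 2. The stereocentre is bought with 1 and no later step touches a bond to it.

## Alternatives that were turned down

**Alternative 1: the textbook route, aryl–alkyl cross-coupling on a purchased ring.**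
- Disconnection: the C6–C1' bond.
- Forward key step: hydroboration of the terminal alkene of diene acetate A2 and B-alkyl Suzuki coupling with aryl triflate A1 (PdCl2(dppf), K3PO4) to give A3.
- Reason turned down: A1 needs three to four steps of protection and activation that build no skeleton, and the coupling forms one bond and none of the ring. The decisive point is the end game: A3 must lose an acetal and the acetonide, the latter by hydroxide or alkoxide, which also cleaves the C10' acetate. The acetate would then have to be put back in the presence of two phenols and the acid. The chemoselectivity problem of the target is moved, not solved, and the route is longer.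

**Alternative 2: Z-olefination at C8'=C9'.**
- Disconnection: the C8'=C9' double bond.
- Forward key step: cis-selective Wittig reaction of the ylide of phosphonium salt A4 with α-silyloxy aldehyde A5 to give A6.
- Reason turned down: A5 has its stereocentre α to an aldehyde and is exposed to a basic ylide, so erosion of configuration is a structural risk. A4 needs an aromatic-first synthesis with full protection. A6 still needs hydrolysis of a hindered, hydrogen-bonded 2,6-disubstituted benzoate and an exchange of silyl for acetyl at C10' in the presence of phenols. The key step forms one bond and leaves both real problems to protecting groups.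

**Alternative 3: ring A by [4+2] cycloaddition.**
- Disconnection: the ring bonds C1–C2 and C5–C6.
- Forward key step: Diels–Alder reaction of ynoate A7 with bis-silyloxy diene A8, then aromatisation by loss of silanol and methanol to give methyl resorcylate A9.
- Reason turned down: a β-alkyl ynoate is a weak dienophile and needs temperatures at which the electron-rich diene degrades. The product is a methyl ester whose saponification (hindered, chelated salicylate) needs hot hydroxide and strips the acetate. A7 costs as many steps as 9, so the same ring would be built with less certainty and a worse end game.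

Key step: step 9

## Route

Remark on the chemistry: the SMILES is read as R at C10' and Z at C8'=C9'. Enantiopure (R)-oct-1-yn-3-ol (1) has the same arrangement of O, H, pentyl and unsaturated carbon and is taken as a commercial starting material.

Step 1
Reactants: 1 (R)-oct-1-yn-3-ol; 2 8-bromooctanoic acid
Product: 5 (11R)-11-hydroxyhexadec-9-ynoic acid, via dilithiated alkynol 3 (not isolated), via lithium 8-bromooctanoate 4 (not isolated)
Conditions: 1, n-BuLi (2.05 equiv), THF/DMPU, −78 → 0 °C; 2, LiN(SiMe3)2 (1.0 equiv), THF, −78 °C; combine, 0 °C → rt; then 1 M HCl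
Reagents that add atoms: none
Why: SN2 alkylation of a lithium acetylide by a primary bromide; the acetylide carbon of 3 is far more nucleophilic than its alkoxide oxygen, and 4 has no proton that could quench it. The stereocentre comes with 1 and no bond to it is touched.

Step 2
Reactants: 5 (11R)-11-hydroxyhexadec-9-ynoic acid
Product: 6 (9Z,11R)-11-hydroxyhexadec-9-enoic acid
Conditions: H2 (1 atm), Pd/CaCO3 poisoned with Pb(OAc)2 (Lindlar catalyst), quinoline, EtOAc, rt
Reagents that add atoms: none
Why: Lindlar semi-hydrogenation; syn delivery of hydrogen on the poisoned palladium surface should give the Z-alkene, and quinoline holds the reduction at the alkene stage. C11 is not involved.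

Step 3
Reactants: 6 (9Z,11R)-11-hydroxyhexadec-9-enoic acid
Product: 8 (9Z,11R)-11-acetoxyhexadec-9-enoic acid, via mixed acetic anhydride 7 (not isolated)
Conditions: Ac2O (3 equiv), pyridine, DMAP (cat.), CH2Cl2, 0 °C → rt; then H2O, THF, rt
Reagents that add atoms: acetic anhydride, CC(=O)OC(C)=O; water, O
Why: Standard DMAP-catalysed acetylation of a secondary alcohol; the carboxyl group is acetylated as well to mixed anhydride 7, which aqueous pyridine hydrolyses back to the acid while the alkyl acetate stays.

Step 4
Reactants: 8 (9Z,11R)-11-acetoxyhexadec-9-enoic acid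
Product: 9 (9Z,11R)-11-acetoxyhexadec-9-enoyl chloride
Conditions: 1-chloro-N,N,2-trimethylprop-1-en-1-amine (1.2 equiv), CH2Cl2, 0 °C → rt; used crude
Reagents that add atoms: 1-chloro-N,N,2-trimethylprop-1-en-1-amine, CC(C)=C(Cl)N(C)C
Why: The α-chloroenamine turns a carboxylic acid into its chloride under neutral conditions without free HCl, so the allylic acetate and the Z-alkene see no acid; the amide by-product is inert in step 7.

Step 5
Reactants: 10 2,2-dimethyl-1,3-dioxane-4,6-dione (Meldrum's acid)
Product: 11 3-(allyloxy)-3-oxopropanoic acid (allyl hydrogen malonate)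
Conditions: allyl alcohol (1.05 equiv), PhMe, 110 °C
Reagents that add atoms: allyl alcohol, C=CCO
Why: Thermal alcoholysis of Meldrum's acid opens the ring to the malonic half ester with loss of acetone.

Step 6
Reactants: 11 3-(allyloxy)-3-oxopropanoic acid; 12 2,2,6-trimethyl-4H-1,3-dioxin-4-one
Product: 15 allyl 4-(2,2-dimethyl-4-oxo-4H-1,3-dioxin-6-yl)-3-oxobutanoate, via allyl malonyl chloride 13 (not isolated), via lithium dienolate 14 (not isolated)
Conditions: 11, 1-chloro-N,N,2-trimethylprop-1-en-1-amine (1.05 equiv), CH2Cl2, 0 °C → rt; 12, LiN(SiMe3)2 (2.2 equiv each), THF, −78 °C; combine at −78 °C; then 1 M HCl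
Reagents that add atoms: none
Why: Vinylogous Claisen acylation; dienolate 14 reacts at its γ-carbon (the former methyl group of 12) with acid chloride 13 at −78 °C, and the second equivalent of 14 takes up the acidic proton of product 15.

Step 7
Reactants: 9 (9Z,11R)-11-acetoxyhexadec-9-enoyl chloride; 15 allyl 4-(2,2-dimethyl-4-oxo-4H-1,3-dioxin-6-yl)-3-oxobutanoate
Product: 16 allyl (11Z,13R)-13-acetoxy-2-[(2,2-dimethyl-4-oxo-4H-1,3-dioxin-6-yl)acetyl]-3-oxooctadec-11-enoate
Conditions: MgCl2 (2 equiv), pyridine (2.7 equiv), CH2Cl2, 0 °C; then 9, 0 °C → rt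
Reagents that add atoms: none
Why: Magnesium-mediated soft enolisation and C-acylation of a β-keto ester; chelation by MgCl2 acidifies C2 of 15 (between ester and ketone) so that pyridine is base enough, and C2 is acylated in preference to the methylene next to the dioxinone. Neither the weak base nor the mild Lewis acid attacks the acetate.

Step 8
Reactants: 16 allyl (11Z,13R)-13-acetoxy-2-[(2,2-dimethyl-4-oxo-4H-1,3-dioxin-6-yl)acetyl]-3-oxooctadec-11-enoate
Product: 18 6-[(12Z,14R)-14-acetoxy-2,4-dioxononadec-12-en-1-yl]-2,2-dimethyl-4H-1,3-dioxin-4-one, via β-keto acid 17 (not isolated)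
Conditions: Pd(PPh3)4 (5 mol %), morpholine (2 equiv), THF, 0 °C; cold 1 M HCl wash
Reagents that add atoms: none
Why: Zerovalent palladium ionises the unsubstituted allyl ester, whose leaving group is the carboxylate of a tricarbonyl compound; morpholine takes the allyl group and acid 17 loses CO2 at once. The internal 1,3-dialkyl allylic acetate binds and ionises much more slowly, so 0 °C and a short reaction time should leave it intact.

Step 9
Reactants: 18 6-[(12Z,14R)-14-acetoxy-2,4-dioxononadec-12-en-1-yl]-2,2-dimethyl-4H-1,3-dioxin-4-one
Product: 22 2-(trimethylsilyl)ethyl 2-[(8Z,10R)-10-acetoxypentadec-8-en-1-yl]-4,6-dihydroxybenzoate, via acylketene 19 (not isolated), via triketo ester 20 (not isolated), via aldol adduct 21 (not isolated)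
Conditions: 2-(trimethylsilyl)ethanol (4 equiv), PhMe, 110 °C; then Et3N (2 equiv), CH2Cl2, rt; work-up with 1 M HCl
Reagents that add atoms: 2-(trimethylsilyl)ethanol, C[Si](C)(C)CCO
Why: Heating 18 causes a retro-hetero-Diels–Alder reaction of the dioxinone ring that expels acetone and gives acylketene 19, which the alcohol captures to give triketo ester 20; this is the known thermolysis of 2,2-dimethyl-1,3-dioxin-4-ones, and the closest precedent for the whole sequence is the biomimetic conversion of diketo-dioxinones into resorcylate esters. Triethylamine then enolises C2 of 20, the only methylene that is doubly activated and also six atoms from a ketone, and C2 adds to the C7 ketone in a 6-(enolendo)-exo-trig aldol closure to give 21. Loss of water from 21 (E1cB; the hydroxyl group is β to two carbonyl groups) and enolisation of the two remaining ketones give ring A of 22, with the ester at C1, OH at C2 and C4 and the chain at C6; aromatisation is the driving force. No stereocentre is created: the two sp3 centres of 21 vanish on aromatisation, and C10' with its acetate and the Z-alkene lie far from the reacting chain and meet only neutral heat, an amine and dilute acid. The selectivity needed is C-aldol (C2 to C7) over the Claisen mode (C6 to C1) and over attack of an enol oxygen on the ketene or the ester to give a pyranone. An excess of the alcohol should make trapping of 19 fast, the poor alkoxide leaving group of the ester disfavours the Claisen and pyranone paths under a mild amine base, and the absence of hydroxide or alkoxide spares the acetate.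

Step 10
Reactants: 22 2-(trimethylsilyl)ethyl 2-[(8Z,10R)-10-acetoxypentadec-8-en-1-yl]-4,6-dihydroxybenzoate
Product: 23 2-[(8Z,10R)-10-acetoxypentadec-8-en-1-yl]-4,6-dihydroxybenzoic acid (the target)
Conditions: Bu4NF (3 equiv), THF, 0 °C → rt; then 1 M HCl to pH 3, 0 °C
Reagents that add atoms: none
Why: Fluoride attacks silicon and the ester fragments by β-elimination to carboxylate, ethene and Me3SiF; no tetrahedral intermediate forms at a carbonyl carbon, so the secondary acetate should be spared. Cold, mild acidification avoids decarboxylation of the β-resorcylic acid.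

## Compound list

1 | (R)-oct-1-yn-3-ol | CCCCC[C@@H](O)C#C | starting material
2 | 8-bromooctanoic acid | OC(=O)CCCCCCCBr | starting material
3 | dilithium (3R)-oct-1-yn-1-id-3-olate (dilithiated 1) | [Li+].[Li+].CCCCC[C@@H]([O-])C#[C-] | intermediate
4 | lithium 8-bromooctanoate | [Li+].[O-]C(=O)CCCCCCCBr | intermediate
5 | (11R)-11-hydroxyhexadec-9-ynoic acid | CCCCC[C@@H](O)C#CCCCCCCCC(=O)O | intermediate
6 | (9Z,11R)-11-hydroxyhexadec-9-enoic acid | CCCCC[C@@H](O)/C=C\CCCCCCCC(=O)O | intermediate
7 | acetic (9Z,11R)-11-acetoxyhexadec-9-enoic anhydride | CCCCC[C@H](/C=C\CCCCCCCC(=O)OC(C)=O)OC(C)=O | intermediate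
8 | (9Z,11R)-11-acetoxyhexadec-9-enoic acid | CCCCC[C@H](/C=C\CCCCCCCC(=O)O)OC(C)=O | intermediate
9 | (9Z,11R)-11-acetoxyhexadec-9-enoyl chloride | CCCCC[C@H](/C=C\CCCCCCCC(=O)Cl)OC(C)=O | intermediate
10 | 2,2-dimethyl-1,3-dioxane-4,6-dione (Meldrum's acid) | CC1(C)OC(=O)CC(=O)O1 | starting material
11 | 3-(allyloxy)-3-oxopropanoic acid (allyl hydrogen malonate) | C=CCOC(=O)CC(=O)O | intermediate
12 | 2,2,6-trimethyl-4H-1,3-dioxin-4-one | CC1=CC(=O)OC(C)(C)O1 | starting material
13 | allyl 3-chloro-3-oxopropanoate (allyl malonyl chloride) | C=CCOC(=O)CC(=O)Cl | intermediate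
14 | lithium 2,2-dimethyl-6-methylidene-6H-1,3-dioxin-4-olate | [Li+].C=C1C=C([O-])OC(C)(C)O1 | intermediate
15 | allyl 4-(2,2-dimethyl-4-oxo-4H-1,3-dioxin-6-yl)-3-oxobutanoate | C=CCOC(=O)CC(=O)CC1=CC(=O)OC(C)(C)O1 | intermediate
16 | allyl (11Z,13R)-13-acetoxy-2-[(2,2-dimethyl-4-oxo-4H-1,3-dioxin-6-yl)acetyl]-3-oxooctadec-11-enoate | CCCCC[C@H](/C=C\CCCCCCCC(=O)C(C(=O)OCC=C)C(=O)CC1=CC(=O)OC(C)(C)O1)OC(C)=O | intermediate
17 | (11Z,13R)-13-acetoxy-2-[(2,2-dimethyl-4-oxo-4H-1,3-dioxin-6-yl)acetyl]-3-oxooctadec-11-enoic acid | CCCCC[C@H](/C=C\CCCCCCCC(=O)C(C(=O)O)C(=O)CC1=CC(=O)OC(C)(C)O1)OC(C)=O | intermediate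
18 | 6-[(12Z,14R)-14-acetoxy-2,4-dioxononadec-12-en-1-yl]-2,2-dimethyl-4H-1,3-dioxin-4-one | CCCCC[C@H](/C=C\CCCCCCCC(=O)CC(=O)CC1=CC(=O)OC(C)(C)O1)OC(C)=O | intermediate
19 | (6R,7Z)-16,18,20,22-tetraoxodocosa-7,21-dien-6-yl acetate (acylketene) | CCCCC[C@H](/C=C\CCCCCCCC(=O)CC(=O)CC(=O)C=C=O)OC(C)=O | intermediate
20 | 2-(trimethylsilyl)ethyl (15Z,17R)-17-acetoxy-3,5,7-trioxodocos-15-enoate | CCCCC[C@H](/C=C\CCCCCCCC(=O)CC(=O)CC(=O)CC(=O)OCC[Si](C)(C)C)OC(C)=O | intermediate
21 | 2-(trimethylsilyl)ethyl 2-[(8Z,10R)-10-acetoxypentadec-8-en-1-yl]-2-hydroxy-4,6-dioxocyclohexane-1-carboxylate (ring stereocentres transient, undefined) | CCCCC[C@H](/C=C\CCCCCCCC1(O)CC(=O)CC(=O)C1C(=O)OCC[Si](C)(C)C)OC(C)=O | intermediate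
22 | 2-(trimethylsilyl)ethyl 2-[(8Z,10R)-10-acetoxypentadec-8-en-1-yl]-4,6-dihydroxybenzoate | CCCCC[C@H](/C=C\CCCCCCCc1cc(O)cc(O)c1C(=O)OCC[Si](C)(C)C)OC(C)=O | intermediate
23 | 2-[(8Z,10R)-10-acetoxypentadec-8-en-1-yl]-4,6-dihydroxybenzoic acid | CCCCC[C@H](/C=C\CCCCCCCc1cc(O)cc(O)c1C(=O)O)OC(C)=O | target

## Step count and risk

Total step count: 10. Longest linear sequence: 8 steps (steps 1, 2, 3, 4, 7, 8, 9, 10 from compound 1); the second branch (steps 5 and 6) joins at step 7.

Steps least certain to work:

**Step 9 (key step).** The most likely failure is closure through oxygen instead of carbon: an enol oxygen of 19 or 20 attacks the ketene or the ester and forms a 4-hydroxy-2-pyranone before trapping and C-aldol closure are complete. Slow dehydration of 21 or partial loss of the acetate under base is a second possibility.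

Fallback, from 18 back to 22: the order of events is reversed. Treating 18 with Et3N in CH2Cl2 at rt, without heating, should bring about the same aldol closure and dehydration while the carboxyl terminus is still locked in the dioxinone, so that no pyranone can form. This gives 5-[(8Z,10R)-10-acetoxypentadec-8-en-1-yl]-7-hydroxy-2,2-dimethyl-4H-1,3-benzodioxin-4-one F1. Irradiation of F1 at 300 nm in CH2Cl2 with 2-(trimethylsilyl)ethanol then opens the benzodioxinone by photochemical cycloreversion to a quinoketene, which the alcohol captures under neutral conditions, and the route is rejoined at 22.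

**Step 8.** The risk is competing ionisation of the C14 allylic acetate by zerovalent palladium, with amination, loss of configuration or Z/E scrambling, and early aldol aromatisation of 18 by morpholine.

Fallback, from 9 and 12 back to 18: this avoids palladium and replaces steps 5 to 8. Dienolate 14 (from 12, as in step 6) is acylated with acetyl chloride to give 2,2-dimethyl-6-(2-oxopropyl)-4H-1,3-dioxin-4-one F2. LiN(iPr)2 (2.1 equiv, THF, −78 °C) converts F2 into dilithium 2,2-dimethyl-6-(2-oxidoprop-2-en-1-ylidene)-6H-1,3-dioxin-4-olate F3. F3 is acylated at its terminal carbon by acid chloride 9 at −78 °C and quenched cold with AcOH, which returns the route at 18. At this temperature an acid chloride should react far faster than a secondary acetate.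

**Step 1.** The risk is slow or incomplete C-alkylation because the lithium carboxylate 4 is aggregated and poorly soluble, with O-alkylation and elimination as side paths.

Fallback, from 1 back to 8: the electrophile carries the future carboxyl carbon as a protected alcohol. Dianion 3 is alkylated with 2-[(8-bromooctyl)oxy]tetrahydro-2H-pyran F4 to give (6R)-16-(tetrahydro-2H-pyran-2-yloxy)hexadec-7-yn-6-ol F5. Acetylation (Ac2O, pyridine) gives (6R)-16-(tetrahydro-2H-pyran-2-yloxy)hexadec-7-yn-6-yl acetate F6, and Lindlar semi-hydrogenation as in step 2 gives (6R,7Z)-16-(tetrahydro-2H-pyran-2-yloxy)hexadec-7-en-6-yl acetate F7. Removal of the acetal (pyridinium p-toluenesulfonate, MeOH) gives (6R,7Z)-16-hydroxyhexadec-7-en-6-yl acetate F8, and oxidation of the primary alcohol (TEMPO, PhI(OAc)2, MeCN/H2O) returns the route at 8. The acetal carbon of F4 to F7 is a mixture of epimers of no consequence.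

**Step 10.** The risk is attack of basic fluoride or adventitious hydroxide on the acetate, and decarboxylation of the product during work-up.

Fallback, from 18 back to 23: the ester is changed at the key step and cleaved by a different mechanism. Thermolysis of 18 with allyl alcohol in place of the silyl alcohol, then Et3N as in step 9, should give allyl 2-[(8Z,10R)-10-acetoxypentadec-8-en-1-yl]-4,6-dihydroxybenzoate F9. Pd(PPh3)4 and morpholine (THF, 0 °C) remove the allyl group as in step 8 and give 23 directly.

## Further compounds

F1 | step 9 | 5-[(8Z,10R)-10-acetoxypentadec-8-en-1-yl]-7-hydroxy-2,2-dimethyl-4H-1,3-benzodioxin-4-one | CCCCC[C@H](/C=C\CCCCCCCc1cc(O)cc2OC(C)(C)OC(=O)c12)OC(C)=O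
F2 | step 8 | 2,2-dimethyl-6-(2-oxopropyl)-4H-1,3-dioxin-4-one | CC(=O)CC1=CC(=O)OC(C)(C)O1
F3 | step 8 | dilithium 2,2-dimethyl-6-(2-oxidoprop-2-en-1-ylidene)-6H-1,3-dioxin-4-olate | [Li+].[Li+].C=C([O-])C=C1C=C([O-])OC(C)(C)O1
F4 | step 1 | 2-[(8-bromooctyl)oxy]tetrahydro-2H-pyran | BrCCCCCCCCOC1CCCCO1
F5 | step 1 | (6R)-16-(tetrahydro-2H-pyran-2-yloxy)hexadec-7-yn-6-ol | CCCCC[C@@H](O)C#CCCCCCCCCOC1CCCCO1
F6 | step 1 | (6R)-16-(tetrahydro-2H-pyran-2-yloxy)hexadec-7-yn-6-yl acetate | CCCCC[C@H](C#CCCCCCCCCOC1CCCCO1)OC(C)=O
F7 | step 1 | (6R,7Z)-16-(tetrahydro-2H-pyran-2-yloxy)hexadec-7-en-6-yl acetate | CCCCC[C@H](/C=C\CCCCCCCCOC1CCCCO1)OC(C)=O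
F8 | step 1 | (6R,7Z)-16-hydroxyhexadec-7-en-6-yl acetate | CCCCC[C@H](/C=C\CCCCCCCCO)OC(C)=O
F9 | step 10 | allyl 2-[(8Z,10R)-10-acetoxypentadec-8-en-1-yl]-4,6-dihydroxybenzoate | CCCCC[C@H](/C=C\CCCCCCCc1cc(O)cc(O)c1C(=O)OCC=C)OC(C)=O
A1 | alternative 1 | 7-(methoxymethoxy)-2,2-dimethyl-4-oxo-4H-1,3-benzodioxin-5-yl trifluoromethanesulfonate | CC1(C)OC(=O)c2c(OS(=O)(=O)C(F)(F)F)cc(OCOC)cc2O1
A2 | alternative 1 | (8Z,10R)-pentadeca-1,8-dien-10-yl acetate | CCCCC[C@H](/C=C\CCCCCC=C)OC(C)=O
A3 | alternative 1 | 5-[(8Z,10R)-10-acetoxypentadec-8-en-1-yl]-7-(methoxymethoxy)-2,2-dimethyl-4H-1,3-benzodioxin-4-one | CCCCC[C@H](/C=C\CCCCCCCc1cc(OCOC)cc2OC(C)(C)OC(=O)c12)OC(C)=O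
A4 | alternative 2 | {8-[2-(methoxycarbonyl)-3,5-bis(methoxymethoxy)phenyl]octyl}triphenylphosphonium bromide | [Br-].COCOc1cc(OCOC)c(C(=O)OC)c(CCCCCCCC[P+](c2ccccc2)(c2ccccc2)c2ccccc2)c1
A5 | alternative 2 | (2R)-2-[(tert-butyldimethylsilyl)oxy]heptanal | CCCCC[C@@H](O[Si](C)(C)C(C)(C)C)C=O
A6 | alternative 2 | methyl 2-[(8Z,10R)-10-[(tert-butyldimethylsilyl)oxy]pentadec-8-en-1-yl]-4,6-bis(methoxymethoxy)benzoate | CCCCC[C@@H](O[Si](C)(C)C(C)(C)C)/C=C\CCCCCCCc1cc(OCOC)cc(OCOC)c1C(=O)OC
A7 | alternative 3 | methyl (11Z,13R)-13-acetoxyoctadec-11-en-2-ynoate | CCCCC[C@H](/C=C\CCCCCCCC#CC(=O)OC)OC(C)=O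
A8 | alternative 3 | 1-methoxy-1,3-bis(trimethylsilyloxy)buta-1,3-diene | COC(O[Si](C)(C)C)=CC(=C)O[Si](C)(C)C
A9 | alternative 3 | methyl 2-[(8Z,10R)-10-acetoxypentadec-8-en-1-yl]-4,6-dihydroxybenzoate | CCCCC[C@H](/C=C\CCCCCCCc1cc(O)cc(O)c1C(=O)OC)OC(C)=O
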